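The data are simulated with made-up constants; noise was put on by code.

Start from slowness: target fades over hours to days and heat changes the pace, so count a new flask's time on the clock of a run already made.

| setting | Saturday's | Monday's | teal | amber |
|---|---|---|---|---|
| substrate | 0.39 M (in portions, 4) | 0.58 M (in portions, 4) | 0.78 M (in portions, 4) | 0.78 M |
| reagent in the second phase | 1.3 equiv | 1.3 equiv | 1.30 equiv | 1.30 equiv |
| temperature | 55 °C | 75 °C | 90 °C | 60 °C |
| remark | run made earlier; portions every 5.0 min | run made earlier; portions every 5.0 min | the portions of substrate follow each other after 5.0 min, the first at the start | everything together at the start |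
| time |  |  | 20 h | 80 h |
| volume of the second phase over the first |  |  | 0.50 | 0.50 |

| run | time / h | target / % | isomer of the product / % |
|---|---|---|---|
| Saturday's | 15.0 | 80.6 | 5.9 |
| Saturday's | 30.0 | 79.3 | 13.4 |
| Saturday's | 60.0 | 64.8 | 25.3 |
| Saturday's | 72.0 | 59.3 | 29.3 |
| Saturday's | 96.0 | 50.9 | 36.4 |
| Monday's | 3.00 | 76.8 | 13.0 |
| Monday's | 8.00 | 54.1 | 28.5 |
| Monday's | 15.0 | 37.0 | 38.0 |
| Monday's | 25.0 | 26.1 | 38.0 |
| Monday's | 30.0 | 23.1 | 37.1 |

(standard deviation of a reading: 0.5 percentage points)

- which one finishes higher in share of target in all that became target or isomer of the product or over-reaction product ("neither" within 2 percentage points) (teal / amber / neither)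
- share of target in all that became target or isomer of the product or over-reaction product, teal
- share of target in all that became target or isomer of the product or over-reaction product, amber

- in the second phase: reagent in the second phase; everything else is in the first
- charges count per volume of the first phase; a concentration in a rate is the amount of a species over the volume of its own phase; every rate counts per litre of the first phase
- candidate steps: reagent in the reaction phase <-> reagent in the second phase; substrate + reagent in the reaction phase -> target; target <-> isomer of the product; target -> over-reaction product
- the earlier runs hold the two phases in the same ratio of volumes as the flask asked about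

Climb the ladder from the fast end. Teal's portions are in after 15.0 min, and amber has its charge at the start. On the next rung substrate, the limiting reagent at 1.30 equiv, turns into target: on Saturday target plus isomer still grows from 86.5% at 15.0 h to 92.7% at 30.0 h, while on Monday it falls from 89.8% at 3.00 h to 82.6% at 8.00 h. Then target passes on. Its mean constant, ln of first over last reading per hour between them, is 0.00567 h⁻¹ on Saturday and 0.0445 h⁻¹ on Monday. Their quotient is the clock ratio, 7.84, for the step from 55 °C to 75 °C.

Spread its logarithm evenly over the degrees, assuming every step speeds alike. Amber's 80 h then counts as 17.1 h of Monday's time, and teal's 20 h as 93.7 h. The mean itself is a poor curve: Monday's constant at the head, 0.0701 h⁻¹, is larger than in the tail, 0.0244 h⁻¹, and one exponential at the mean would say 46.7% for amber and 1.55% for teal. Read the curve instead. Amber's counted time lies between Monday's readings at 15.0 h and 25.0 h, which gives 34.4%. Teal lies past the last reading, so carrying the tail on gives a less sure 4.87%.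

The forecast, reckoned separately, says amber, with teal at 5% (2% to 10%) and amber at 36% (30% to 42%), on the ground that “the target's decay dominates”.

The simulation gives amber: teal 5.67%, amber 34.5%.

    reagent in the reaction phase ⇌ reagent in the second phase, rate k1*([reagent in the reaction phase] - [reagent in the second phase]/K1) per volume of the first phase (partition coefficient = 0.872, kL = 1.19 h⁻¹)
    substrate + reagent in the reaction phase → target (k = 21.9 M⁻¹ h⁻¹, Ea = 92.0 kJ mol⁻¹)
    target ⇌ isomer of the product (K = 0.551, k = 0.369 h⁻¹, Ea = 116 kJ mol⁻¹, ΔH = −59.0 kJ mol⁻¹)
    target → over-reaction product (k = 0.194 h⁻¹, Ea = 128 kJ mol⁻¹)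
    (constants at 90 °C)

In teal, target and isomer relax together with a half-life of 0.667 h, and over-reaction by itself halves target in 3.6 h, both short against 20 h. Teal ends with 90.6% over-reaction product, amber with 19.8%. Teal stopped at 12 h counts as 56.2 h of Monday's time, and the tail gives 12.2% target; the computed flask holds 14.4%.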